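**Strategy.** Rings A and B are the same 2,4-dioxygenated 5-(1,1-dimethylallyl)phenyl unit, so one aldehyde, made by aromatic Claisen rearrangement of a prenyl ether, supplies both. The pyran ring is disconnected at O1–C2 and C3–C4: ring A carries O1 ortho and O7 para to benzylic C4 and is therefore a latent ortho-quinone methide, while C2, C3 and ring B form an arylacetaldehyde. In one operation a chiral secondary amine adds the aldehyde enamine to the methide carbon (C3–C4, C3 set as R) and the released phenol O1 closes onto C2 as a lactol. The precursors are a 2-(tosylmethyl)phenol and a silylated arylacetaldehyde; the lactol hydroxyl is later removed by ionic reduction.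

Key step: step 8

Remark: atoms are numbered as in the isoflavan (O1, C2, C3, C4, C4a to C8a in ring A, primed numbers in ring B); TBS is tert-butyldimethylsilyl. Lactol 14 is carried on as a mixture of C2 anomers and enol ether 10 as a mixture of alkene isomers, because both elements are erased in the following operation.

**Step 1**
Reactants: 1 2,4-dihydroxybenzaldehyde; 2 1-bromo-3-methylbut-2-ene (prenyl bromide)
Product: 3 2-hydroxy-4-[(3-methylbut-2-en-1-yl)oxy]benzaldehyde
Conditions: K2CO3 (1.0 equiv), acetone, rt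
Reagents that add atoms: none
Why: Williamson etherification, selective for the 4-hydroxyl because the 2-hydroxyl is held in a hydrogen bond to the formyl group and is the weaker nucleophile.

**Step 2**
Reactants: 3 2-hydroxy-4-[(3-methylbut-2-en-1-yl)oxy]benzaldehyde
Product: 4 2-[(tert-butyldimethylsilyl)oxy]-4-[(3-methylbut-2-en-1-yl)oxy]benzaldehyde
Conditions: TBSCl, imidazole, DMF, rt
Reagents that add atoms: tert-butyldimethylsilyl chloride (TBSCl), CC(C)(C)[Si](C)(C)Cl
Why: Standard silylation of a phenol, which removes the chelated hydroxyl and places a bulky group next to C3 so that the coming rearrangement is steered to C5.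

**Step 3**
Reactants: 4 2-[(tert-butyldimethylsilyl)oxy]-4-[(3-methylbut-2-en-1-yl)oxy]benzaldehyde
Product: 5 2-[(tert-butyldimethylsilyl)oxy]-4-hydroxy-5-(2-methylbut-3-en-2-yl)benzaldehyde
Conditions: PhNEt2, 190 °C, sealed tube
Reagents that add atoms: none
Why: Aromatic Claisen rearrangement, a [3,3]-sigmatropic shift that delivers the prenyl group with allylic inversion as a 1,1-dimethylallyl group to C5, since C3 lies between two oxygen substituents and is too crowded for a quaternary carbon and the meta silyloxy donor directs para to itself; tautomerisation then restores the arene.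

**Step 4**
Reactants: 5 2-[(tert-butyldimethylsilyl)oxy]-4-hydroxy-5-(2-methylbut-3-en-2-yl)benzaldehyde
Product: 6 2,4-bis[(tert-butyldimethylsilyl)oxy]-5-(2-methylbut-3-en-2-yl)benzaldehyde
Conditions: TBSCl, imidazole, DMF, 50 °C
Reagents that add atoms: tert-butyldimethylsilyl chloride (TBSCl), CC(C)(C)[Si](C)(C)Cl
Why: Silylation of the hindered phenol under non-acidic conditions, which avoids acid-induced cyclisation of the phenol onto the neighbouring 1,1-dimethylallyl group.

**Step 5**
Reactants: 6 2,4-bis[(tert-butyldimethylsilyl)oxy]-5-(2-methylbut-3-en-2-yl)benzaldehyde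
Product: 8 5-[(tert-butyldimethylsilyl)oxy]-2-(hydroxymethyl)-4-(2-methylbut-3-en-2-yl)phenol, via salicylaldehyde 7 (not isolated)
Conditions: K2CO3 (20 mol %), MeOH/THF, 0 °C; then NaBH4, 0 °C
Reagents that add atoms: none
Why: Base-catalysed methanolysis should cleave only the unhindered silyl ether ortho to the formyl group (it gives a chelated phenoxide), while the silyl ether beside the quaternary carbon is shielded; carbonyl reduction by NaBH4 in the same flask then gives the salicyl alcohol.

**Step 6**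
Reactants: 8 5-[(tert-butyldimethylsilyl)oxy]-2-(hydroxymethyl)-4-(2-methylbut-3-en-2-yl)phenol
Product: 9 5-[(tert-butyldimethylsilyl)oxy]-4-(2-methylbut-3-en-2-yl)-2-[(4-methylbenzenesulfonyl)methyl]phenol
Conditions: p-TolSO2Na, HCO2H, THF/H2O, rt
Reagents that add atoms: sodium p-toluenesulfinate, Cc1ccc(cc1)S(=O)[O-].[Na+]
Why: Acid-promoted benzylic substitution of the SN1 type, in which the benzylic cation stabilised by the ortho hydroxyl and para silyloxy groups is captured at sulfur by the sulfinate to give the sulfone.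

**Step 7**
Reactants: 6 2,4-bis[(tert-butyldimethylsilyl)oxy]-5-(2-methylbut-3-en-2-yl)benzaldehyde
Product: 11 2-{2,4-bis[(tert-butyldimethylsilyl)oxy]-5-(2-methylbut-3-en-2-yl)phenyl}acetaldehyde, via methyl enol ether 10 (not isolated)
Conditions: Ph3P(CH2OMe)Cl, KN(SiMe3)2, THF, 0 °C; then 1 M HCl, THF, 0 °C to rt
Reagents that add atoms: (methoxymethyl)triphenylphosphonium chloride, COC[P+](c1ccccc1)(c1ccccc1)c1ccccc1.[Cl-]; water, O
Why: Wittig one-carbon homologation with the methoxymethylene ylide followed by mild acid hydrolysis of the enol ether, conditions under which aryl silyl ethers and the terminal alkene should persist.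

**Step 8**
Reactants: 9 5-[(tert-butyldimethylsilyl)oxy]-4-(2-methylbut-3-en-2-yl)-2-[(4-methylbenzenesulfonyl)methyl]phenol; 11 2-{2,4-bis[(tert-butyldimethylsilyl)oxy]-5-(2-methylbut-3-en-2-yl)phenyl}acetaldehyde (1.5 equiv)
Product: 14 (3R)-3-{2,4-bis[(tert-butyldimethylsilyl)oxy]-5-(2-methylbut-3-en-2-yl)phenyl}-7-[(tert-butyldimethylsilyl)oxy]-6-(2-methylbut-3-en-2-yl)-3,4-dihydro-2H-1-benzopyran-2-ol (mixture of C2 anomers), via ortho-quinone methide 12 (not isolated), via open-chain aldehyde 13 (not isolated)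
Conditions: (R)-2-[diphenyl(trimethylsilyloxy)methyl]pyrrolidine (20 mol %), Na2CO3 (1.2 equiv), CH2Cl2/H2O, 0 °C to rt
Reagents that add atoms: none
Why: Na2CO3 deprotonates the phenol of 9 and 1,4-elimination of p-toluenesulfinate releases ortho-quinone methide 12 (stabilised by the para silyloxy group at O7), while the amine condenses with 11 to the E-enamine, whose nucleophilic carbon (future C3) adds to the exocyclic methylene (future C4) in a conjugate addition that rearomatises ring A, and hydrolysis of the iminium ion gives 13 and returns the catalyst. The closest known reaction type is the aminocatalytic Michael addition–hemiacetalisation (formal [4+2] annulation) of aldehydes with ortho-quinone methides generated in situ from 2-(sulfonylmethyl)phenols. The pyran ring closes by 6-exo-trig attack of the phenol oxygen O1 on the C2 carbonyl, a reversible hemiacetalisation that should lie on the side of the ring. C3 is controlled by the catalyst, whose diphenyl(trimethylsilyloxy)methyl group shields one face of the s-trans E-enamine so that 12 approaches the open face, which for the R catalyst corresponds to 3R here (the aryl group outranks the new CH2 group, so the descriptor is the reverse of that seen with simple alkyl aldehydes); the anomeric centre C2 is not controlled and is erased in step 9. The step needs C–C bond formation at the methide carbon rather than oligomerisation of 12, and closure by O1 alone, which are secured by the slow release of 12 in the presence of excess enamine and by the silyl ethers on O7, O2' and O4' that leave O1 as the only free phenol (a free O2' would lead to a benzofuran). Lactol formation masks the α-aryl aldehyde and the α-branched product should no longer form an enamine readily, which protects C3 from epimerisation.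

**Step 9**
Reactants: 14 (3R)-3-{2,4-bis[(tert-butyldimethylsilyl)oxy]-5-(2-methylbut-3-en-2-yl)phenyl}-7-[(tert-butyldimethylsilyl)oxy]-6-(2-methylbut-3-en-2-yl)-3,4-dihydro-2H-1-benzopyran-2-ol
Product: 15 (3R)-3-{2,4-bis[(tert-butyldimethylsilyl)oxy]-5-(2-methylbut-3-en-2-yl)phenyl}-7-[(tert-butyldimethylsilyl)oxy]-6-(2-methylbut-3-en-2-yl)-3,4-dihydro-2H-1-benzopyran
Conditions: Et3SiH, BF3·OEt2, CH2Cl2, −78 °C
Reagents that add atoms: none
Why: Ionic reduction of the lactol through the cyclic oxocarbenium ion, where hydride capture at −78 °C should outrun deprotonation at C3, so the O1–C2 bond and the C3 configuration are kept while the monosubstituted alkenes and aryl silyl ethers are inert.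

**Step 10**
Reactants: 15 (3R)-3-{2,4-bis[(tert-butyldimethylsilyl)oxy]-5-(2-methylbut-3-en-2-yl)phenyl}-7-[(tert-butyldimethylsilyl)oxy]-6-(2-methylbut-3-en-2-yl)-3,4-dihydro-2H-1-benzopyran
Product: 16 Manuifolin E, 4-[(3R)-7-hydroxy-6-(2-methylbut-3-en-2-yl)-3,4-dihydro-2H-1-benzopyran-3-yl]-6-(2-methylbut-3-en-2-yl)benzene-1,3-diol
Conditions: Bu4NF, AcOH, THF, 0 °C to rt
Reagents that add atoms: none
Why: Fluoride-induced cleavage of the three aryl silyl ethers under buffered, non-acidic conditions, which spares the 1,1-dimethylallyl groups ortho to the freed phenols and the C3 stereocentre.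

**Compound list**
1 | 2,4-dihydroxybenzaldehyde | O=Cc1ccc(O)cc1O | starting material
2 | 1-bromo-3-methylbut-2-ene (prenyl bromide) | CC(C)=CCBr | starting material
3 | 2-hydroxy-4-[(3-methylbut-2-en-1-yl)oxy]benzaldehyde | O=Cc1ccc(OCC=C(C)C)cc1O | intermediate
4 | 2-[(tert-butyldimethylsilyl)oxy]-4-[(3-methylbut-2-en-1-yl)oxy]benzaldehyde | O=Cc1ccc(OCC=C(C)C)cc1O[Si](C)(C)C(C)(C)C | intermediate
5 | 2-[(tert-butyldimethylsilyl)oxy]-4-hydroxy-5-(2-methylbut-3-en-2-yl)benzaldehyde | O=Cc1cc(C(C)(C)C=C)c(O)cc1O[Si](C)(C)C(C)(C)C | intermediate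
6 | 2,4-bis[(tert-butyldimethylsilyl)oxy]-5-(2-methylbut-3-en-2-yl)benzaldehyde | O=Cc1cc(C(C)(C)C=C)c(O[Si](C)(C)C(C)(C)C)cc1O[Si](C)(C)C(C)(C)C | intermediate
7 | 4-[(tert-butyldimethylsilyl)oxy]-2-hydroxy-5-(2-methylbut-3-en-2-yl)benzaldehyde (salicylaldehyde, not isolated) | O=Cc1cc(C(C)(C)C=C)c(O[Si](C)(C)C(C)(C)C)cc1O | intermediate
8 | 5-[(tert-butyldimethylsilyl)oxy]-2-(hydroxymethyl)-4-(2-methylbut-3-en-2-yl)phenol | OCc1cc(C(C)(C)C=C)c(O[Si](C)(C)C(C)(C)C)cc1O | intermediate
9 | 5-[(tert-butyldimethylsilyl)oxy]-4-(2-methylbut-3-en-2-yl)-2-[(4-methylbenzenesulfonyl)methyl]phenol | Cc1ccc(cc1)S(=O)(=O)Cc1cc(C(C)(C)C=C)c(O[Si](C)(C)C(C)(C)C)cc1O | intermediate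
10 | 1-(2-methoxyethenyl)-2,4-bis[(tert-butyldimethylsilyl)oxy]-5-(2-methylbut-3-en-2-yl)benzene (methyl enol ether, alkene isomers, not isolated) | COC=Cc1cc(C(C)(C)C=C)c(O[Si](C)(C)C(C)(C)C)cc1O[Si](C)(C)C(C)(C)C | intermediate
11 | 2-{2,4-bis[(tert-butyldimethylsilyl)oxy]-5-(2-methylbut-3-en-2-yl)phenyl}acetaldehyde | O=CCc1cc(C(C)(C)C=C)c(O[Si](C)(C)C(C)(C)C)cc1O[Si](C)(C)C(C)(C)C | intermediate
12 | 3-[(tert-butyldimethylsilyl)oxy]-4-(2-methylbut-3-en-2-yl)-6-methylidenecyclohexa-2,4-dien-1-one (ortho-quinone methide, not isolated) | C=C1C=C(C(C)(C)C=C)C(O[Si](C)(C)C(C)(C)C)=CC1=O | intermediate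
13 | (2R)-2-{2,4-bis[(tert-butyldimethylsilyl)oxy]-5-(2-methylbut-3-en-2-yl)phenyl}-3-{4-[(tert-butyldimethylsilyl)oxy]-2-hydroxy-5-(2-methylbut-3-en-2-yl)phenyl}propanal (open-chain aldehyde, not isolated) | O=C[C@H](Cc1cc(C(C)(C)C=C)c(O[Si](C)(C)C(C)(C)C)cc1O)c1cc(C(C)(C)C=C)c(O[Si](C)(C)C(C)(C)C)cc1O[Si](C)(C)C(C)(C)C | intermediate
14 | (3R)-3-{2,4-bis[(tert-butyldimethylsilyl)oxy]-5-(2-methylbut-3-en-2-yl)phenyl}-7-[(tert-butyldimethylsilyl)oxy]-6-(2-methylbut-3-en-2-yl)-3,4-dihydro-2H-1-benzopyran-2-ol (C2 anomers) | OC1Oc2cc(O[Si](C)(C)C(C)(C)C)c(C(C)(C)C=C)cc2C[C@@H]1c1cc(C(C)(C)C=C)c(O[Si](C)(C)C(C)(C)C)cc1O[Si](C)(C)C(C)(C)C | intermediate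
15 | (3R)-3-{2,4-bis[(tert-butyldimethylsilyl)oxy]-5-(2-methylbut-3-en-2-yl)phenyl}-7-[(tert-butyldimethylsilyl)oxy]-6-(2-methylbut-3-en-2-yl)-3,4-dihydro-2H-1-benzopyran | C=CC(C)(C)c1cc2c(cc1O[Si](C)(C)C(C)(C)C)OC[C@@H](c1cc(C(C)(C)C=C)c(O[Si](C)(C)C(C)(C)C)cc1O[Si](C)(C)C(C)(C)C)C2 | intermediate
16 | Manuifolin E, 4-[(3R)-7-hydroxy-6-(2-methylbut-3-en-2-yl)-3,4-dihydro-2H-1-benzopyran-3-yl]-6-(2-methylbut-3-en-2-yl)benzene-1,3-diol | C=CC(C)(C)c1cc2c(cc1O)OC[C@@H](c1cc(C(C)(C)C=C)c(O)cc1O)C2 | target

**Step count.** Total: 10 steps. Longest linear sequence: 9 steps (steps 1, 2, 3, 4, 5, 6, 8, 9, 10); the branch through step 7 has 8.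

**Steps most likely to fail**

1. Step 8. The facial selectivity of the enamine addition may be poor, the quinone methide may oligomerise before it is intercepted, or C3 may epimerise by enolisation of the open-chain α-aryl aldehyde before the lactol closes. The fallback sets out from 11 and returns to the route at 14. Aldehyde 11 is oxidised (NaClO2, NaH2PO4, 2-methylbut-2-ene, tBuOH/H2O) to {2,4-bis[(tert-butyldimethylsilyl)oxy]-5-(2-methylbut-3-en-2-yl)phenyl}acetic acid F1. This is activated with pivaloyl chloride and iPr2NEt as the mixed pivalic anhydride F2, which is not isolated. A chiral isothiourea Lewis base such as tetramisole (the enantiomer that leads to 3R, to be chosen in a pilot run) converts F2 into an acyl ammonium enolate. The enolate adds to quinone methide 12, released from 9 with Cs2CO3, and lactonises with release of the catalyst (Michael addition–lactonisation) to the (3R)-dihydrocoumarin F3. Reduction of F3 with iBu2AlH in CH2Cl2 at −78 °C gives lactol 14.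

2. Step 9. The configuration at C3 may be lost if the oxocarbenium ion is deprotonated to the 4H-chromene enol ether and reprotonated before hydride arrives. The fallback sets out from 14 and returns at 15 without any cation at C2. NaBH4 in EtOH at 0 °C reduces the open-chain aldehyde tautomer of 14 to (2R)-2-{2,4-bis[(tert-butyldimethylsilyl)oxy]-5-(2-methylbut-3-en-2-yl)phenyl}-3-{4-[(tert-butyldimethylsilyl)oxy]-2-hydroxy-5-(2-methylbut-3-en-2-yl)phenyl}propan-1-ol F4. A Mitsunobu cyclisation (PPh3, diisopropyl azodicarboxylate, THF, 0 °C) of the only free phenol onto the primary alcohol then gives 15.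

3. Step 3. The rearrangement may be accompanied by migration to C3, by further isomerisation of the 1,1-dimethylallyl group (abnormal Claisen pathway), by loss of the prenyl group, or by silyl transfer at the high temperature. The fallback sets out from 1 and returns at 6 without any sigmatropic step. Aldehyde 1 is brominated at C5 (N-bromosuccinimide, MeCN, 0 °C) to 5-bromo-2,4-dihydroxybenzaldehyde F5. Both phenols are silylated (TBSCl, imidazole, DMF) to 5-bromo-2,4-bis[(tert-butyldimethylsilyl)oxy]benzaldehyde F6. A branch-selective Suzuki–Miyaura coupling of F6 with 3-methylbut-2-en-1-ylboronic acid pinacol ester (Pd(OAc)2, a bulky biaryl dialkylphosphine chosen for coupling at the γ-carbon, K3PO4, THF/H2O, 40 °C) installs the 1,1-dimethylallyl group and gives 6.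

**Further compounds**
F1 | step 8 | {2,4-bis[(tert-butyldimethylsilyl)oxy]-5-(2-methylbut-3-en-2-yl)phenyl}acetic acid | OC(=O)Cc1cc(C(C)(C)C=C)c(O[Si](C)(C)C(C)(C)C)cc1O[Si](C)(C)C(C)(C)C
F2 | step 8 | {2,4-bis[(tert-butyldimethylsilyl)oxy]-5-(2-methylbut-3-en-2-yl)phenyl}acetic pivalic anhydride | CC(C)(C)C(=O)OC(=O)Cc1cc(C(C)(C)C=C)c(O[Si](C)(C)C(C)(C)C)cc1O[Si](C)(C)C(C)(C)C
F3 | step 8 | (3R)-3-{2,4-bis[(tert-butyldimethylsilyl)oxy]-5-(2-methylbut-3-en-2-yl)phenyl}-7-[(tert-butyldimethylsilyl)oxy]-6-(2-methylbut-3-en-2-yl)-3,4-dihydro-2H-1-benzopyran-2-one | O=C1Oc2cc(O[Si](C)(C)C(C)(C)C)c(C(C)(C)C=C)cc2C[C@@H]1c1cc(C(C)(C)C=C)c(O[Si](C)(C)C(C)(C)C)cc1O[Si](C)(C)C(C)(C)C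
F4 | step 9 | (2R)-2-{2,4-bis[(tert-butyldimethylsilyl)oxy]-5-(2-methylbut-3-en-2-yl)phenyl}-3-{4-[(tert-butyldimethylsilyl)oxy]-2-hydroxy-5-(2-methylbut-3-en-2-yl)phenyl}propan-1-ol | OC[C@H](Cc1cc(C(C)(C)C=C)c(O[Si](C)(C)C(C)(C)C)cc1O)c1cc(C(C)(C)C=C)c(O[Si](C)(C)C(C)(C)C)cc1O[Si](C)(C)C(C)(C)C
F5 | step 3 | 5-bromo-2,4-dihydroxybenzaldehyde | O=Cc1cc(Br)c(O)cc1O
F6 | step 3 | 5-bromo-2,4-bis[(tert-butyldimethylsilyl)oxy]benzaldehyde | O=Cc1cc(Br)c(O[Si](C)(C)C(C)(C)C)cc1O[Si](C)(C)C(C)(C)C
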